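## Structural features

The target is a daucane-type hydroazulene: a cyclopentane (C1–C5) and a cycloheptane (C5–C10 and C1) share the C1–C5 bond. C1 is the quaternary carbon with the angular methyl, C4 the tertiary carbinol bearing the isopropyl group, C5 the ring-fusion methine, C6 the carbinol carbon esterified with 4-methoxybenzoic acid, and C8/C9 the epoxide carbons with a methyl on C8. The ring fusion is trans (H-5 anti to the C1 methyl); the C4 hydroxyl lies on the face of the C1 methyl, the C6 oxygen on the face of H-5, and the epoxide oxygen on the face of the C6 oxygen. C1, C5, C4 and C6 are contiguous. Fragile elements are the trisubstituted epoxide (acid, hydride), the aryl ester, the β-relationship of the C4 hydroxyl to C6 (retro-aldol or dehydration whenever C6 is a ketone) and any β,γ-unsaturated C6 ketone on the way (reconjugation). The real difficulty is the quaternary C1 next to a trans ring fusion that an angular-methyl hydroazulene does not adopt by itself: the trans fusion is expected to be preferred only once C4 carries its isopropyl group on the face of H-5. The order in which C4 and C5 are set is therefore decisive: a carbon nucleophile adding to a cis-fused C4 ketone should enter from the convex face and give the wrong C4 epimer. The key step exploits the division of the seven-membered ring into a five-carbon unit C5–C9 with oxygen on C6 (a vinylcyclopropane that is a silyl enol ether) and a two-carbon unit C10–C1 carrying the angular methyl (a 1,1-disubstituted alkene), joined through the tether C2–C4, so that one cycloaddition of an achiral chain closes both rings and sets C1.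

## Logic of the disconnections

28 is cut at the acyl C–O bond on C6 into 26 and 27. Acylation of a secondary alcohol is the most dependable last step, and it leaves the C6 hydroxyl free until then to direct the epoxidation. The forward step must acylate the secondary hydroxyl in the presence of the tertiary one without opening the epoxide.

26 is cut at the two epoxide C–O bonds to give 25. The homoallylic C6 hydroxyl sits on the face where the oxygen is needed, so a directed epoxidation removes C8 and C9 as stereochemical problems. The demand is syn delivery to a trisubstituted alkene.

25 is cut at C6–H to give 24. A hydride delivered from the C4 oxygen gives the anti-1,3-diol; an external hydride on the trans-fused ketone would come from the other face. 24 is traced to 22 by moving the alkene into conjugation, and 22 to 20 by cutting the C8–CH3 bond (conjugate addition, then dehydrogenation). This reduces the seven-membered ring to a plain enone; the demand is a deconjugation that survives until the reduction.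

20 is traced to its C5 epimer 19 and that to 18 by adjusting C6. With the C4 substituents in place the cis-fused 19 holds the isopropyl group cis to C6 on the cyclopentane, so equilibration through the C6 ketone should move it to 20. The demand is enolisation toward the hindered C5 without retro-aldol cleavage.

18 is cut at C3–H and then at the C4–O bond (through 17 and 16) to give 15, and 15 at the C4–isopropyl bond to give 14 and so 13. On the cis-fused bicycle reagents approach C4 from the convex face, the face of the C1 methyl. An oxygen delivered there to a C3=C4 alkene gives the required carbinol, whereas an isopropyl nucleophile added to the ketone would give its epimer. The price is three operations for one carbinol; the demand is face- and chemoselective epoxidation.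

13 is traced through 12 and 11 to 10. The C6 carbonyl is taken down to a protected alcohol so that the C4 ketone can be unveiled without creating an acidic 1,3-diketone, and the C7=C8 alkene is kept so that reoxidation returns an enone directly.

10 is cut at the C7=C8 unsaturation to give 9; the silyl enol ether from the cycloaddition is the regiodefined handle for this dehydrogenation.

9 is cut at C1–C5 and C9–C10 to give 8, removing both rings and both stereocentres. The written configurations of 8 and 9 were checked and are consistent: Z enol ether, cis fusion, C1 as in the target and C5 epimeric to it. The demand is enantioface control on an achiral chain, and tolerance of an enol silane and an allylic ketal by a cationic metal.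

8 is cut at O–Si to give 7, and 7 at the acyl–cyclopropyl bond to give 5 and 6. 5 is traced through 4 to 3, and 3 is cut at C2–C3 to give 1 and 2. The demand is enol silane formation on a β-keto ketal without β-elimination.

## Other disconnections considered

Alternative 1: The cut is through C7–C8 and C1–C10, so the seven-membered ring is built onto a cyclopentenone. The rhodium carbenoid from methyl 2-diazobut-3-enoate A2 (Rh2(S-DOSP)4 or its enantiomer) would cyclopropanate the ethoxyvinyl group of 2-(1-ethoxyethenyl)-3-methylcyclopent-2-en-1-one A1, and the cis-divinylcyclopropane would rearrange (Cope) to the bicyclic vinylogous ester A3.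
- In its favour: it is convergent and belongs to a well-documented, highly enantioselective reaction class. It places a carbon substituent on C8 with the C8=C9 alkene already in its final position; on this point it is better than the chosen plan, which spends three steps there.
- Against it: the Cope step must create the quaternary C1 at the hindered, electron-poor β-carbon of an enone. The C8 ester must be reduced to a methyl group. In A3, C5 is trigonal, so an isopropyl nucleophile would meet C4 with only the remote C1 to distinguish the faces, and the adduct is prone to lose the C4 oxygen by vinylogous elimination. A syn hydrogenation of the C5=C6 enol ether would give the wrong H-5/H-6 relationship.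
- Comparison: on structure it is equal for C1, better for C8/C9 and worse for the C4–C5–C6 triad. On mechanism it uses a known reaction class where the chosen plan uses an untested substrate class, which is an advantage of the alternative. On step economy it is shorter to the bicycle and probably similar overall.

Alternative 2: The cut is the C1–CH3 bond together with C4–C5. Copper-catalysed addition of AlMe3 (CuTC, chiral phosphoramidite) to 3-(4-methyl-3-oxopentyl)cyclohept-2-en-1-one A4 would create C1, and the aluminium enolate would add through C5 to the side-chain ketone to give the hydroxy ketone A5.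
- In its favour: it is very short, and one operation would deliver C1, C4 and C5. A5 is the 7,8-dihydro analogue of 20 and would join the same endgame after one dehydrogenation, so in step count it is clearly better than the chosen plan.
- Against it: seven-membered enones are less dependable in this addition than six-membered ones, and aluminium enolates add sluggishly to hindered ketones. The aldol sets C4 and C5 in a single event with four possible diastereomers. The cis-fused isomer with the isopropyl group on the other face is expected to be of similar stability, so neither kinetic nor thermodynamic control is assured, and retro-aldol exchange would scramble rather than repair.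
- Comparison: on structure the two are equal, since the same intermediate type is reached. On mechanism both have an unproven key event; that of the alternative bears on diastereocontrol, that of the chosen plan on reactivity. The chosen plan sets C4 and C5 one at a time by a convex-face rule and a strain-driven equilibration, which is the safer stereochemical argument, at the price of many more steps.

Alternative 3: The cut is C1–C5 and C1–C10. The carbenoid carbon of (5R)-2-diazo-5-(2-methoxy-4-methylphenyl)-6-methyl-5-(triethylsilyloxy)heptan-3-one A6 (Rh2(OAc)4, or Cu(MeCN)4PF6 with a chiral bis(oxazoline)) would add across the ipso–ortho bond of the arene, and the norcaradiene would open to the cycloheptatriene A7.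
- In its favour: the intramolecular Buchner reaction is a classical entry to hydroazulenones, and the ring carbons, the C8 methyl and the C6 oxygen come from a cheap cresol ether. The C4 carbinol with its isopropyl group is in place before the rings form, so the facial problem at C4 that shapes the chosen plan does not arise; on this point the alternative is better.
- Against it: a diazo ketone with a methyl group on the diazo carbon is prone to 1,2-hydride shift. C1 would be set relative to C4 only by substrate control. A7 carries an extra C2 ketone to delete and three ring double bonds to sort into one C8=C9 alkene, a trans ring fusion and a C6 carbinol. Cycloheptatrienes also undergo 1,5-hydrogen shifts.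
- Comparison: on structure it is better for C4 and the C8 methyl and worse in oxidation-level editing. On mechanism it is a known reaction type, an advantage over the chosen plan, but with a known competing path. On step economy the bicycle arises in one step, yet the precursor needs its own asymmetric synthesis and the redox corrections are expected to make the route no shorter.

Key step: step 6

Assumption on the catalyst: the (R)-BINAP complex is taken to give the (1S,5R) enantiomer 9; if the sense of induction is the opposite, the (S)-ligand is used and nothing else changes.
Remark on locants: C1 to C10 as defined under Structural features are used for all bicyclic compounds.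

Step 1
Reactants: 1 ethyl acetoacetate; 2 3-chloro-2-methylprop-1-ene
Product: 3 ethyl 6-methyl-3-oxohept-6-enoate
Conditions: NaH, THF, 0 °C; n-BuLi, 0 °C; then 2, 0 °C to rt; aq. NH4Cl
Reagents that add atoms: none
Why: Weiler dianion alkylation: the more reactive γ-carbanion of the acetoacetate dianion is alkylated by the allylic chloride, which joins C3 to C2 and brings in C1, C10 and the future angular methyl.

Step 2
Reactants: 3 ethyl 6-methyl-3-oxohept-6-enoate
Product: 4 ethyl 2-[2-(3-methylbut-3-en-1-yl)-1,3-dioxolan-2-yl]acetate
Conditions: HOCH2CH2OH, PPTS (cat.), benzene, reflux, Dean–Stark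
Reagents that add atoms: ethane-1,2-diol, OCCO
Why: Acid-catalysed ketalisation of the ketone (the ester is inert) masks C4 and removes the acidic 1,3-dicarbonyl; the weak acid with azeotropic removal of water should spare the 1,1-disubstituted alkene.

Step 3
Reactants: 4 ethyl 2-[2-(3-methylbut-3-en-1-yl)-1,3-dioxolan-2-yl]acetate
Product: 5 N-methoxy-N-methyl-2-[2-(3-methylbut-3-en-1-yl)-1,3-dioxolan-2-yl]acetamide
Conditions: MeNH(OMe)·HCl, i-PrMgCl, THF, −20 to 0 °C
Reagents that add atoms: N,O-dimethylhydroxylamine hydrochloride, CNOC.Cl
Why: Weinreb amide formation from the ester with the magnesium amide; the low temperature limits deprotonation next to the ketal.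

Step 4
Reactants: 5 N-methoxy-N-methyl-2-[2-(3-methylbut-3-en-1-yl)-1,3-dioxolan-2-yl]acetamide; 6 cyclopropylmagnesium bromide
Product: 7 1-cyclopropyl-2-[2-(3-methylbut-3-en-1-yl)-1,3-dioxolan-2-yl]ethan-1-one
Conditions: THF, 0 °C; aq. NH4Cl
Reagents that add atoms: none
Why: Weinreb ketone synthesis: the chelated tetrahedral intermediate prevents over-addition and releases the cyclopropyl ketone on work-up.

Step 5
Reactants: 7 1-cyclopropyl-2-[2-(3-methylbut-3-en-1-yl)-1,3-dioxolan-2-yl]ethan-1-one
Product: 8 (Z)-tert-butyl{[1-cyclopropyl-2-[2-(3-methylbut-3-en-1-yl)-1,3-dioxolan-2-yl]ethenyl]oxy}dimethylsilane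
Conditions: TBSOTf, Et3N, CH2Cl2, −78 to 0 °C
Reagents that add atoms: tert-butyldimethylsilyl trifluoromethanesulfonate, CC(C)(C)[Si](C)(C)OS(=O)(=O)C(F)(F)F
Why: Soft enolisation (silyl triflate and amine) avoids a free enolate β to the ketal, which could open the dioxolane by E1cB elimination; only the C5 methylene can enolise, and A(1,3) strain between the cyclopropyl group and the quaternary ketal carbon favours the Z isomer with the tether trans to the cyclopropane.

Step 6
Reactants: 8 (Z)-tert-butyl{[1-cyclopropyl-2-[2-(3-methylbut-3-en-1-yl)-1,3-dioxolan-2-yl]ethenyl]oxy}dimethylsilane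
Product: 9 cis-fused (1S,5R) bicyclic C6 tert-butyldimethylsilyl enol ether (C6=C7) with C4 dioxolane and C1 methyl
Conditions: [Rh((R)-BINAP)]SbF6 (10 mol%, halide-free, preformed from [Rh(cod)2]SbF6, (R)-BINAP and H2), 2,6-di-tert-butyl-4-methylpyridine (10 mol%), ClCH2CH2Cl, 60 °C
Reagents that add atoms: none
Why: Proposed new method: the closest known reaction type is the cationic rhodium–bisphosphine (5+2) cycloaddition of tethered alkene–vinylcyclopropanes, which accepts 1,1-disubstituted alkenes and is enantioselective with BINAP; untested is a silyloxy group on the vinyl carbon that carries the cyclopropane. Monovalent rhodium should bind the enol ether and the cyclopropane, cleave the proximal bond C7–C9 to a σ,π-allyl rhodacyclohexene, insert the tethered alkene at the allyl terminus C5 (bond C1–C5) and reductively eliminate from the eight-membered rhodacycle (bond C9–C10), leaving the double bond at C6=C7 as the silyl enol ether. The five-membered ring closes by exo insertion of the alkene across the three-atom tether, the seven-membered ring by C(sp3)–C(sp3) reductive elimination. C1 and C5 are created together in the insertion: their cis relation follows from syn addition of the Rh–C5 bond across the alkene within the short tether, and their absolute sense from the C2-symmetric ligand, which distinguishes the faces of the prochiral alkene. The electron-rich enol ether should bind the cationic metal at least as well as a simple alkene, and the Z geometry places the tether trans to the cyclopropyl group as in the known E-configured substrates. After insertion the metal sits on the neopentyl carbon C10, which has no β-hydrogen on C1, so reductive elimination has no β-hydride competitor on that side. The hindered pyridine protects the enol silane and the allylic ketal from adventitious acid.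

Step 7
Reactants: 9 cis-fused bicyclic C6 silyl enol ether with C4 dioxolane
Product: 10 cis-fused enone (C6 ketone and C7=C8) with C4 dioxolane
Conditions: Pd(OAc)2 (1.1 equiv), MeCN, rt to 40 °C
Reagents that add atoms: none
Why: Saegusa–Ito oxidation: palladation of the enol silane at C7 and β-hydride elimination from C8 give the enone; the neutral medium should leave the β-keto ketal and the cis C5 centre untouched.

Step 8
Reactants: 10 cis-fused enone with C4 dioxolane
Product: 11 cis-fused allylic alcohol (C6 hydroxyl on the face of the five-membered ring and C7=C8) with C4 dioxolane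
Conditions: NaBH4, CeCl3·7H2O, MeOH, −40 °C
Reagents that add atoms: none
Why: Luche 1,2-reduction; hydride is expected from the face away from the five-membered ring, but the C6 configuration is of no consequence because C6 is reoxidised in step 15; the purpose is to remove the C6 carbonyl before C4 is unveiled.

Step 9
Reactants: 11 cis-fused allylic alcohol with C4 dioxolane
Product: 12 C6 tert-butyldimethylsilyl ether of 11
Conditions: TBSCl, imidazole, DMF, rt to 40 °C
Reagents that add atoms: tert-butyldimethylsilyl chloride, CC(C)(C)[Si](C)(C)Cl
Why: Silyl ether formation; the group is base-stable and a poor leaving group β to the coming C4 ketone.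

Step 10
Reactants: 12 C6 silyl ether with C4 dioxolane
Product: 13 cis-fused C4 ketone with C6 silyloxy group and C7=C8
Conditions: PPTS, acetone/H2O, 50 °C
Reagents that add atoms: water, O
Why: Acid-catalysed ketal hydrolysis, now ordinary because the ketal is no longer β to a carbonyl; a cyclopentanone next to this ring fusion is expected to prefer the cis fusion, so enolisation toward C5 is harmless.

Step 11
Reactants: 13 cis-fused C4 ketone
Product: 14 C3=C4 enol trifluoromethanesulfonate
Conditions: KN(SiMe3)2, THF, −78 °C; PhNTf2, −78 to 0 °C
Reagents that add atoms: N-phenylbis(trifluoromethanesulfonimide), O=S(=O)(N(c1ccccc1)S(=O)(=O)C(F)(F)F)C(F)(F)F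
Why: Kinetic deprotonation at the C3 methylene (the C5 methine is flanked by two fully substituted carbons) and O-sulfonylation give the less substituted enol triflate.

Step 12
Reactants: 14 C3=C4 enol trifluoromethanesulfonate
Product: 15 cis-fused diene with C3=C4 bearing the isopropyl group on C4
Conditions: i-PrMgCl, Fe(acac)3 (5 mol%), THF/NMP, −30 °C
Reagents that add atoms: isopropylmagnesium chloride, CC(C)[Mg]Cl
Why: Iron-catalysed alkyl–alkenyl cross-coupling of an enol triflate with a secondary Grignard reagent installs the isopropyl carbon skeleton without creating a stereocentre.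

Step 13
Reactants: 15 cis-fused diene
Product: 16 3,4-epoxide with the oxygen on the face of the C1 methyl and H-5
Conditions: mCPBA, NaHCO3, CH2Cl2, −20 to 0 °C
Reagents that add atoms: 3-chloroperoxybenzoic acid, O=C(OO)c1cccc(Cl)c1
Why: Prilezhaev epoxidation of the more electron-rich trisubstituted cyclopentene (the other alkene is disubstituted and deactivated by the allylic silyloxy group); attack from the convex face of the cis-fused bicycle, anti to C6 on the neighbouring C5, places the C4 oxygen on the face of the C1 methyl as in the target.

Step 14
Reactants: 16 3,4-epoxide
Product: 18 cis-fused diol (C4 tertiary hydroxyl on the face of the C1 methyl; C6 allylic hydroxyl), via silyl-protected tertiary carbinol 17 (not isolated)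
Conditions: LiEt3BH, THF, 0 °C to rt; aqueous work-up; Bu4NF, THF, rt
Reagents that add atoms: none
Why: SN2 hydride opening of the trisubstituted epoxide at the secondary carbon C3 leaves the C4–O bond intact and gives the isopropyl carbinol; fluoride then removes the silyl ether.

Step 15
Reactants: 18 cis-fused diol
Product: 20 trans-fused hydroxy enone (C6 ketone and C7=C8; H-5 anti to the C1 methyl and to the C4 hydroxyl), via cis-fused hydroxy enone 19 (not isolated)
Conditions: Dess–Martin periodinane, NaHCO3, CH2Cl2, 0 °C; then DBU (cat.), toluene, 40 °C
Reagents that add atoms: none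
Why: Dess–Martin oxidation touches only the secondary allylic alcohol; in 19 the isopropyl group is cis to C6 on the cyclopentane, so amine-catalysed enolisation toward C5 and reprotonation should funnel the material to the trans-fused epimer, in which the isopropyl group is trans to C6 and the hydroxyl can hydrogen-bond to the ketone.

Step 16
Reactants: 20 trans-fused hydroxy enone
Product: 22 trans-fused β-methyl enone (C6 ketone and C7=C8 with methyl on C8; C4 trimethylsilyl ether), via bis(trimethylsilyl) enol ether 21 (not isolated)
Conditions: Me2CuLi, Me3SiCl, THF, −78 °C; then Pd(OAc)2, MeCN, rt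
Reagents that add atoms: lithium dimethylcuprate, [Li+].C[Cu-]C; chlorotrimethylsilane, C[Si](C)(C)Cl
Why: Cuprate 1,4-addition with silyl chloride trapping (which also silylates the tertiary alkoxide), then Saegusa–Ito oxidation, restores the unsaturation as the β-methyl enone; the transient C8 stereocentre disappears.

Step 17
Reactants: 22 trans-fused β-methyl enone
Product: 24 trans-fused β,γ-unsaturated ketone (C6 ketone and C8=C9; free C4 hydroxyl), via silylated β,γ-unsaturated ketone 23 (not isolated)
Conditions: KOt-Bu, THF, 0 °C; inverse quench into cold aq. AcOH; then Bu4NF/AcOH, THF, 0 °C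
Reagents that add atoms: none
Why: Classical deconjugation: thermodynamic γ-deprotonation to the through-conjugated endocyclic dienolate, then kinetic α-protonation at C7 on inverse acidic quench; the silyl ether blocks retro-aldol cleavage under base and buffered fluoride then frees the hydroxyl without reconjugation.

Step 18
Reactants: 24 trans-fused β,γ-unsaturated ketone
Product: 25 anti-4,6-diol with C8=C9 (C6 hydroxyl on the face of H-5)
Conditions: Me4NBH(OAc)3, MeCN/AcOH, −20 °C
Reagents that add atoms: none
Why: Evans–Saksena hydroxyl-directed reduction: the borohydride bound to the C4 oxygen delivers hydride to the face of C6 that is syn to the C4–O bond, which gives the anti-1,3-diol and sets C6; the cold, weakly acidic medium should not move the alkene.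

Step 19
Reactants: 25 anti-4,6-diol with C8=C9
Product: 26 8,9-epoxy-4,6-diol with the epoxide oxygen on the face of the C6 hydroxyl
Conditions: VO(acac)2 (5 mol%), t-BuOOH, CH2Cl2, 0 °C to rt
Reagents that add atoms: tert-butyl hydroperoxide, CC(C)(C)OO
Why: Vanadium-catalysed hydroxyl-directed epoxidation of the homoallylic alcohol delivers the oxygen syn to the C6 hydroxyl and so sets C8 and C9.

Step 20
Reactants: 26 8,9-epoxy-4,6-diol; 27 4-methoxybenzoyl chloride
Product: 28 target, (1R,4R,5S,6S,8R,9S)-8,9-epoxy-4-hydroxy-4-isopropyl-1,8-dimethylbicyclic C6 4-methoxybenzoate (CNP0235939.1)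
Conditions: Et3N, DMAP (cat.), CH2Cl2, 0 °C to rt
Reagents that add atoms: none
Why: DMAP-catalysed acylation of the secondary alcohol; the tertiary alcohol is too hindered to compete and the amine scavenges HCl so the epoxide survives.

Compound list

1 | ethyl acetoacetate | CCOC(=O)CC(C)=O | starting material
2 | 3-chloro-2-methylprop-1-ene | C=C(C)CCl | starting material
3 | ethyl 6-methyl-3-oxohept-6-enoate | CCOC(=O)CC(=O)CCC(C)=C | intermediate
4 | ethyl 2-[2-(3-methylbut-3-en-1-yl)-1,3-dioxolan-2-yl]acetate | CCOC(=O)CC1(CCC(C)=C)OCCO1 | intermediate
5 | N-methoxy-N-methyl-2-[2-(3-methylbut-3-en-1-yl)-1,3-dioxolan-2-yl]acetamide | CON(C)C(=O)CC1(CCC(C)=C)OCCO1 | intermediate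
6 | cyclopropylmagnesium bromide | Br[Mg]C1CC1 | starting material
7 | 1-cyclopropyl-2-[2-(3-methylbut-3-en-1-yl)-1,3-dioxolan-2-yl]ethan-1-one | C=C(C)CCC1(OCCO1)CC(=O)C1CC1 | intermediate
8 | (Z)-tert-butyl{[1-cyclopropyl-2-[2-(3-methylbut-3-en-1-yl)-1,3-dioxolan-2-yl]ethenyl]oxy}dimethylsilane | C=C(C)CCC1(OCCO1)/C=C(\O[Si](C)(C)C(C)(C)C)C1CC1 | intermediate
9 | cis-fused (1S,5R) bicycle: C6 tert-butyldimethylsilyl enol ether (C6=C7), C4 ethylene ketal, C1 methyl cis to H-5 | CC(C)(C)[Si](C)(C)OC1=CCCC[C@@]2(C)CCC3(OCCO3)[C@@H]12 | intermediate
10 | cis-fused enone: C6 ketone, C7=C8, C4 ethylene ketal | O=C1C=CCC[C@@]2(C)CCC3(OCCO3)[C@@H]12 | intermediate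
11 | cis-fused allylic alcohol: C6 hydroxyl trans to H-5 (expected epimer), C7=C8, C4 ethylene ketal | O[C@H]1C=CCC[C@@]2(C)CCC3(OCCO3)[C@@H]12 | intermediate
12 | C6 tert-butyldimethylsilyl ether of 11 | CC(C)(C)[Si](C)(C)O[C@H]1C=CCC[C@@]2(C)CCC3(OCCO3)[C@@H]12 | intermediate
13 | cis-fused C4 ketone, C6 silyloxy, C7=C8 | CC(C)(C)[Si](C)(C)O[C@H]1C=CCC[C@@]2(C)CCC(=O)[C@@H]12 | intermediate
14 | C3=C4 enol trifluoromethanesulfonate of 13 | CC(C)(C)[Si](C)(C)O[C@H]1C=CCC[C@@]2(C)CC=C(OS(=O)(=O)C(F)(F)F)[C@@H]12 | intermediate
15 | cis-fused diene: C3=C4 with isopropyl on C4, C7=C8, C6 silyloxy | CC(C)(C)[Si](C)(C)O[C@H]1C=CCC[C@@]2(C)CC=C(C(C)C)[C@@H]12 | intermediate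
16 | 3,4-epoxide of 15, oxygen on the face of the C1 methyl and H-5 | CC(C)(C)[Si](C)(C)O[C@H]1C=CCC[C@@]2(C)C[C@@H]3O[C@]3(C(C)C)[C@@H]12 | intermediate
17 | cis-fused C4 carbinol (hydroxyl on the face of the C1 methyl, isopropyl opposite), C6 silyloxy, C7=C8 | CC(C)(C)[Si](C)(C)O[C@H]1C=CCC[C@@]2(C)CC[C@@](O)(C(C)C)[C@@H]12 | intermediate
18 | cis-fused 4,6-diol, C7=C8 | O[C@H]1C=CCC[C@@]2(C)CC[C@@](O)(C(C)C)[C@@H]12 | intermediate
19 | cis-fused hydroxy enone: C6 ketone, C7=C8, C4 carbinol | O=C1C=CCC[C@@]2(C)CC[C@@](O)(C(C)C)[C@@H]12 | intermediate
20 | trans-fused hydroxy enone: H-5 anti to the C1 methyl and to the C4 hydroxyl | O=C1C=CCC[C@@]2(C)CC[C@@](O)(C(C)C)[C@H]12 | intermediate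
21 | trans-fused C6 trimethylsilyl enol ether (C6=C7), C8 methyl (both C8 epimers), C4 trimethylsilyl ether | C[Si](C)(C)OC1=CC(C)CC[C@@]2(C)CC[C@@](O[Si](C)(C)C)(C(C)C)[C@H]12 | intermediate
22 | trans-fused β-methyl enone: C6 ketone, C7=C8 with methyl on C8, C4 trimethylsilyl ether | O=C1C=C(C)CC[C@@]2(C)CC[C@@](O[Si](C)(C)C)(C(C)C)[C@H]12 | intermediate
23 | trans-fused β,γ-unsaturated ketone: C6 ketone, C8=C9, C4 trimethylsilyl ether | O=C1CC(C)=CC[C@@]2(C)CC[C@@](O[Si](C)(C)C)(C(C)C)[C@H]12 | intermediate
24 | trans-fused β,γ-unsaturated ketone with free C4 hydroxyl | O=C1CC(C)=CC[C@@]2(C)CC[C@@](O)(C(C)C)[C@H]12 | intermediate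
25 | trans-fused anti-4,6-diol, C8=C9, C6 hydroxyl cis to H-5 | O[C@H]1CC(C)=CC[C@@]2(C)CC[C@@](O)(C(C)C)[C@H]12 | intermediate
26 | 8,9-epoxy-4,6-diol, epoxide oxygen on the face of the C6 hydroxyl | O[C@H]2C[C@@]3(C)O[C@H]3C[C@@]3(C)CC[C@@](O)(C(C)C)[C@H]23 | intermediate
27 | 4-methoxybenzoyl chloride | COc1ccc(C(=O)Cl)cc1 | starting material
28 | CNP0235939.1, (1R,4R,5S,6S,8R,9S) C6 4-methoxybenzoate of 26 | COc1ccc(C(=O)O[C@H]2C[C@@]3(C)O[C@H]3C[C@@]3(C)CC[C@@](O)(C(C)C)[C@H]23)cc1 | target

Total step count: 20. Longest linear sequence: 20 steps (1 to 28); 2, 6 and 27 enter as commercial reagents.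

Steps least certain to work

Step 6 (key step, proposed new method). Most likely failure: no productive cycloaddition, either because the hindered trisubstituted enol silane binds or cleaves the cyclopropane too slowly, or because the cationic metal or trace acid ionises the allylic ketal and desilylates the enol ether. Low enantioface discrimination on this more substituted vinylcyclopropane is the second risk.

Fallback in known chemistry, from 7 back to 10:
- NaBH4 reduces 7 to the secondary alcohol 1-cyclopropyl-2-[2-(3-methylbut-3-en-1-yl)-1,3-dioxolan-2-yl]ethan-1-ol F1.
- Burgess dehydration (syn elimination toward the C5 methylene, since the cyclopropyl methine would give a strained alkylidenecyclopropane) gives the vinylcyclopropane 2-[(E)-2-cyclopropylethenyl]-2-(3-methylbut-3-en-1-yl)-1,3-dioxolane F2.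
- F2 belongs to the established substrate class, so [Rh((R)-BINAP)]SbF6 should convert it into the cis-fused cycloheptene with C6=C7 and the C4 dioxolane F3.
- mCPBA from the face away from the five-membered ring gives the 6,7-epoxide F4.
- Diethylaluminium 2,2,6,6-tetramethylpiperidide removes a C8 hydrogen and opens the epoxide to the allylic alcohol with C6 hydroxyl and C7=C8 F5 (the C6 epimer of 11).
- Dess–Martin oxidation returns the enone 10.

Step 13. Most likely failure: poor face discrimination in the epoxidation, because the pseudo-axial C1 methyl on the convex face may hinder the peracid as much as C6 does on the other face; competing epoxidation of C7=C8 is the lesser risk. Fallback, from 15 back to 17: the facial preference is turned round by an anti addition. N-Bromosuccinimide in aqueous acetone forms the bromonium ion on the face the peracid prefers, and water opens it at the tertiary C4 from the opposite face to give the bromohydrin with C3 bromide and C4 hydroxyl F6. Bu3SnH with AIBN removes the bromine and gives 17. This is the route to use if the peracid proves to favour the face of the seven-membered ring.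

Step 15. Most likely failure: retro-aldol cleavage of the C4–C5 bond through the tertiary alkoxide (which would scramble C4), loss of water to the C4=C5 enone, or an equilibration that stops short because enolisation toward the hindered C5 is slow. Fallback, from 18 back to 22: after the same oxidation, 19 is silylated (Me3SiOTf, 2,6-lutidine) to the cis-fused trimethylsilyl ether of the hydroxy enone F7. DBU then equilibrates C5 with no alkoxide available for fragmentation, giving the trans-fused trimethylsilyl ether F8. F8 enters the conditions of step 16 unchanged and rejoins the route at 22.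

Step 17. Most likely failure: deprotonation at the C8 methyl or at C5 instead of C9, or reconjugation during work-up, so that the alkene ends exocyclic or back at C7=C8. Fallback, from 22 back to 24: the thermodynamic dienol silane is made under non-basic, equilibrating conditions (Me3SiCl, NaI, Et3N, MeCN) and isolated as the bis(trimethylsilyl) dienol ether with C6=C7 and C8=C9 F9. Buffered fluoride (Bu4NF/AcOH, THF, −78 °C) releases the dienolate in the presence of the proton source, protonates it at C7 and frees the C4 hydroxyl, giving 24.

Further compounds

F1 | step 6 | 1-cyclopropyl-2-[2-(3-methylbut-3-en-1-yl)-1,3-dioxolan-2-yl]ethan-1-ol (racemic) | C=C(C)CCC1(OCCO1)CC(O)C1CC1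
F2 | step 6 | 2-[(E)-2-cyclopropylethenyl]-2-(3-methylbut-3-en-1-yl)-1,3-dioxolane | C=C(C)CCC1(OCCO1)/C=C/C1CC1
F3 | step 6 | cis-fused cycloheptene with C6=C7, C4 ethylene ketal and C1 methyl | C1=CCCC[C@@]2(C)CCC3(OCCO3)[C@@H]12
F4 | step 6 | 6,7-epoxide of F3, oxygen on the face away from the five-membered ring | [C@H]15O[C@@H]5CCC[C@@]2(C)CCC3(OCCO3)[C@@H]12
F5 | step 6 | cis-fused allylic alcohol with C6 hydroxyl cis to H-5 and C7=C8 (C6 epimer of 11) | O[C@@H]1C=CCC[C@@]2(C)CCC3(OCCO3)[C@@H]12
F6 | step 13 | bromohydrin: C3 bromide on the face of the seven-membered ring, C4 hydroxyl on the face of the C1 methyl | CC(C)(C)[Si](C)(C)O[C@H]1C=CCC[C@@]2(C)C[C@@H](Br)[C@@](O)(C(C)C)[C@@H]12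
F7 | step 15 | C4 trimethylsilyl ether of 19 (cis-fused) | O=C1C=CCC[C@@]2(C)CC[C@@](O[Si](C)(C)C)(C(C)C)[C@@H]12
F8 | step 15 | C4 trimethylsilyl ether of 20 (trans-fused) | O=C1C=CCC[C@@]2(C)CC[C@@](O[Si](C)(C)C)(C(C)C)[C@H]12
F9 | step 17 | bis(trimethylsilyl) dienol ether: C6 silyloxy, C6=C7, C8=C9, C4 silyl ether | C[Si](C)(C)OC1=CC(C)=CC[C@@]2(C)CC[C@@](O[Si](C)(C)C)(C(C)C)[C@H]12
A1 | alternative 1 | 2-(1-ethoxyethenyl)-3-methylcyclopent-2-en-1-one | CCOC(=C)C1=C(C)CCC1=O
A2 | alternative 1 | methyl 2-diazobut-3-enoate | C=CC(=[N+]=[N-])C(=O)OC
A3 | alternative 1 | bicyclic vinylogous ester: C4 ketone, C5=C6 ethyl enol ether, C8 methyl ester on C8=C9, C1 methyl | CCOC1=C2C(=O)CC[C@]2(C)CC=C(C(=O)OC)C1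
A4 | alternative 2 | 3-(4-methyl-3-oxopentyl)cyclohept-2-en-1-one | O=C1C=C(CCC(=O)C(C)C)CCCC1
A5 | alternative 2 | trans-fused C6 ketone with C1 methyl and C4 isopropyl carbinol | O=C1CCCC[C@@]2(C)CC[C@@](O)(C(C)C)[C@H]12
A6 | alternative 3 | (5R)-2-diazo-5-(2-methoxy-4-methylphenyl)-6-methyl-5-(triethylsilyloxy)heptan-3-one | CC(=[N+]=[N-])C(=O)C[C@@](O[Si](CC)(CC)CC)(C(C)C)c1ccc(C)cc1OC
A7 | alternative 3 | bicyclic cycloheptatriene: C1 methyl, C2 ketone, C4 triethylsilyloxy isopropyl carbinol, C6 methyl enol ether, C8 methyl | COC1=C2[C@](O[Si](CC)(CC)CC)(C(C)C)CC(=O)[C@]2(C)C=CC(C)=C1
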